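## Analysis of the target

Compound 13, 4-[(2,4-dimethoxy-6-pentylbenzoyl)oxy]-2-hydroxy-6-pentylbenzoic acid, is a depside: two isolated benzene rings joined through an aryl ester, with no further ring. Ring A is the acyl half, a benzoyl group with methoxy groups on its C2 and C4 and a pentyl chain on its C6. Ring B is the phenol half; its atoms are called B1 to B6 here, with the free carboxyl on B1, a free hydroxyl on B2, the ester oxygen on B4 and a pentyl chain on B6. There is no stereocentre and no configured double bond, so the problem is one of constitution only. The aryl ester is an activated ester that hydroxide, alkoxides and amines cleave, and the ortho-hydroxybenzoic acid of ring B loses CO2 on heating or in strong acid; the carboxyl therefore has to be carried masked and freed last under neutral conditions. The difficulties are the fixed 1,2,4,6 substitution of both rings, the need to tell the two ring B hydroxyls apart, and the formation of an ester at a carbonyl flanked by two ortho substituents. The strategy rests on the pattern of ring B: carboxyl on B1, oxygen on B2 and B4 and alkyl on B6 is the substitution of a 6-alkyl-2,4-dioxocyclohexane-1-carboxylate, one oxidation level below the arene. That ring can be assembled from two acyclic esters, so the connectivity of the building blocks fixes every substituent position.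

## Retrosynthetic reasoning

Target 13 is traced back to its benzyl ester 12 by cutting the O–CH2 bond of a benzyl group on the B1 carboxyl. This is the last operation because hydrogenolysis is neutral and cold, touching neither the depside bond nor the decarboxylation-prone hydroxy acid. The benzyl ester is present from the first step of the ring B synthesis, so it costs no extra step.

Compound 12 is cut at the depside C(=O)–O bond into the ring B phenol 6, benzyl 2,4-dihydroxy-6-pentylbenzoate, and the ring A acid chloride 11. This is the one convergent cut that gives two halves of similar size. The forward reaction must acylate O4 and leave O2 alone. The O2–H is hydrogen-bonded to the neighbouring ester carbonyl and shielded by it, so no protecting group is planned for it.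

Acid chloride 11 goes back through acid 10 and aldehyde 9 to 1,3-dimethoxy-5-pentylbenzene 7, the only skeletal cut being the bond between ring A C1 and the carbonyl carbon. Compound 7 already carries both methyl ethers and the pentyl chain. The forward formylation must enter between the pentyl group and a methoxy group, the position para to the other methoxy group, which is where an electrophile is expected to go.

Phenol 6 is taken back to dione 4, benzyl 2,4-dioxo-6-pentylcyclohexane-1-carboxylate, by formally adding two hydrogens; the oxygens on B2 and B4 become ketones. This turns an arene regiochemistry problem into a question of how a cyclohexanedione is connected. The forward step is a halogenation–dehydrohalogenation that removes both sp3 centres of 4.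

Dione 4 is cut at B1–B6 and B3–B4, through the open-chain keto diester 3, into benzyl acetoacetate 1 and methyl (E)-oct-2-enoate 2. B1–B6 lies beta to the B4 carbonyl and is a conjugate-addition bond. B3–B4 is the acyl–carbon bond of a 1,3-dione and is a Claisen bond. Compound 1 supplies B1 with its carboxyl, B2 and B3; compound 2 supplies B4, B5, B6 and the pentyl chain. Both are commercial, so the route starts with its riskiest step.

## Alternatives that were turned down

Alternative 1: Ring A is built de novo on the oxygen of ring B, cutting the depside C–O bond and the C2–C7 bond of a polyketide chain together. Heating dioxinone A2, 6-(2,4-dioxononyl)-2,2-dimethyl-4H-1,3-dioxin-4-one, with the phenol A3, benzyl 2-(benzyloxy)-4-hydroxy-6-pentylbenzoate, opens the dioxinone ring by cycloreversion. The ketene function set free acylates the phenol oxygen to give the triketo ester A4, whose C2 condenses onto the C7 ketone and dehydrates to the depside A1.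
- For it: the ester bond forms by a neutral, unhindered ketene addition before ring A exists. The chosen route has to push an acyl group with two ortho substituents onto a phenol, so on this point alternative 1 is stronger.
- Against it: A1 carries two free phenols on ring A where the target has two methyl ethers. One of them is chelated to the depside carbonyl, so both must be methylated under basic conditions beside a base-labile aryl ester.
- Against it: A4 can also close through oxygen to a pyranone and expel the phenoxide.
- Against it: A3 needs the ring B resorcylate 6 anyway, plus three protecting-group steps, and A2 needs several steps of its own.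
- Comparison: the chosen route buys ring A with its methyl ethers in place (7, three steps to 11) and needs no protection of O2, and is therefore much shorter.

Alternative 2: Ring B is made by benzannulation, cutting B2–B3, B4–B5 and B1–B2. Irradiation of the diazoketone A6, benzyl (E)-5-diazo-4-oxo-3-pentylpent-2-enoate, causes a Wolff rearrangement. The ketene so formed combines with the siloxyalkyne A7 by [2+2] addition, four-electron ring opening and six-electron ring closure to give A5, benzyl 2-hydroxy-6-pentyl-4-(triisopropylsilyloxy)benzoate.
- For it: the polarity of the ketene and the ynol ether fixes the regiochemistry, and the two ring B oxygens emerge chemically differentiated. That is a firmer distinction than the hydrogen-bond-based selectivity used in the chosen route.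
- Against it: the differentiation is the wrong way round. O4 is the oxygen to be acylated, so the silyl group must come off first, which gives 6 with O2 still free and no gain.
- Against it: A6 requires a regiodefined half-ester of a pentyl-substituted butenedioic acid and diazo chemistry, A7 must be made and is sensitive, and the key step is photochemical.
- Comparison: five or six steps to reach 6 against two from commercial esters in the chosen route.

Alternative 3: Ring A is grown by cycloaddition after the depside ester has been formed with an acyclic acid, cutting C1–C2 and C5–C6 of ring A. The ynoate A10, benzyl 2-(benzyloxy)-4-(oct-2-ynoyloxy)-6-pentylbenzoate, is heated with diene A9, 1,1-dimethoxy-3-(trimethylsilyloxy)buta-1,3-diene. The CH2 terminus of A9 bonds to the pentyl-bearing alkyne carbon and the ketene acetal carbon to the carbon next to the carbonyl. Loss of one geminal methoxy group as the alcohol aromatizes the ring to A8.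
- For it: the ester is made from an unhindered alkynoic acid, one methyl ether arrives with the diene, and the remaining phenol of A8 is unchelated and easy to methylate. On these points it is stronger than alternative 1, and it is easier than the hindered acylation of the chosen route.
- Against it: a beta-alkyl ynoate is a sluggish dienophile that needs prolonged heating with a moisture-sensitive diene.
- Against it: the aryl ynoate is an activated ester exposed to a nucleophilic ketene acetal.
- Against it: A3 again requires the ring B synthesis plus protecting-group steps, followed by a methylation and a double hydrogenolysis.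
- Comparison: it builds a ring that can be bought with its substituents as 7, whereas the chosen route spends its one constructive risk on ring B, which has to be made in any case.

Key step: step 1

Remark: compounds 4 and 5 are drawn as diketo tautomers; they should exist largely as enols and as racemic mixtures of diastereomers, which does not matter because both sp3 centres disappear in step 2.

## Route

Step 1
Reactants: 1 benzyl acetoacetate (benzyl 3-oxobutanoate); 2 methyl (E)-oct-2-enoate
Product: 4 benzyl 2,4-dioxo-6-pentylcyclohexane-1-carboxylate, via 1-benzyl 5-methyl 2-acetyl-3-pentylpentanedioate 3 (not isolated)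
Conditions: KOtBu (1.1 equiv), t-BuOH, rt → 80 °C (1 added to the base first, then 2); then 1 M HCl, 0 °C
Reagents that add atoms: none
Why: KOtBu converts 1 into its stabilized enolate, which adds through C2 to C3 of enoate 2 (B1–B6 bond); proton transfer then gives 3 as its beta-keto ester enolate. Under these equilibrating conditions a small share of 3 carries the charge on the acetyl methyl group (a minor equilibrium enolate, not a kinetically generated one), and this carbon attacks the methyl ester carbonyl and expels methoxide (B3–B4 bond). The closest known reaction type is the Michael–Claisen (Dieckmann-type) annulation of acetoacetic esters with alk-2-enoates to 6-alkyl-2,4-dioxocyclohexanecarboxylates. The ring closes in the favoured 6-(enolendo)-exo-trig mode, and every other enolate–carbonyl pairing in 3 would give a four-membered ring. The sequence is pulled forward because the product, a vinylogous acid, is deprotonated irreversibly by the alkoxide. B1 and B6 become stereocentres without control (trans expected under equilibration), and both are erased in step 2. The selectivity needed is survival of the benzyl ester in the presence of liberated methoxide: 1, 3 and 4 are all present as enolates whose benzyl ester carbonyl is part of the delocalized anion, so only the side-chain methyl ester is electrophilic. Adding 2 to the preformed enolate of 1 keeps free tert-butoxide away from the enoate and so avoids its deconjugation or oligomerization.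

Step 2
Reactants: 4 benzyl 2,4-dioxo-6-pentylcyclohexane-1-carboxylate
Product: 6 benzyl 2,4-dihydroxy-6-pentylbenzoate, via benzyl 3-bromo-2,4-dioxo-6-pentylcyclohexane-1-carboxylate 5 (not isolated)
Conditions: Br2 (1.0 equiv), DMF, 0 °C; then 80 °C
Reagents that add atoms: none
Why: Halogenation–dehydrohalogenation aromatization of a cyclohexane-1,3-dione: the enol of 4 is brominated between the two carbonyl groups to give 5, which on warming loses HBr by way of its enol tautomers to a cyclohexadienone that tautomerizes to resorcylate 6. The amide solvent takes up the HBr; no stronger base is added because it would only hold 5 as its unreactive enolate. One equivalent of Br2 limits bromination of the aromatic product.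

Step 3
Reactants: 7 1,3-dimethoxy-5-pentylbenzene
Product: 9 2,4-dimethoxy-6-pentylbenzaldehyde, via N-(2,4-dimethoxy-6-pentylbenzylidene)-N-methylmethanaminium chloride 8 (not isolated)
Conditions: POCl3, DMF, 0 → 80 °C; then H2O, 0 °C → rt
Reagents that add atoms: N,N-dimethylformamide CN(C)C=O; water O
Why: Vilsmeier–Haack formylation: the chloroiminium ion attacks the ring position para to one methoxy group and ortho to the other (C4 of 7) in preference to the position flanked by both methoxy groups. Aqueous work-up hydrolyses iminium salt 8 to the aldehyde.

Step 4
Reactants: 9 2,4-dimethoxy-6-pentylbenzaldehyde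
Product: 10 2,4-dimethoxy-6-pentylbenzoic acid
Conditions: NaClO2, NaH2PO4, 2-methyl-2-butene, t-BuOH/H2O, rt
Reagents that add atoms: sodium chlorite [Na+].[O-]Cl=O
Why: Pinnick oxidation: chlorous acid adds to the aldehyde and fragments to the acid and HOCl. The alkene scavenger removes HOCl before it can chlorinate the electron-rich ring, and the methyl ethers are untouched.

Step 5
Reactants: 10 2,4-dimethoxy-6-pentylbenzoic acid
Product: 11 2,4-dimethoxy-6-pentylbenzoyl chloride
Conditions: (COCl)2, DMF (cat.), CH2Cl2, 0 °C → rt
Reagents that add atoms: oxalyl chloride O=C(Cl)C(=O)Cl
Why: Acid chloride formation through the catalytic chloroiminium species. The neutral, cold conditions suit an acid with two ortho substituents, and 11 should be used crude after evaporation.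

Step 6
Reactants: 6 benzyl 2,4-dihydroxy-6-pentylbenzoate; 11 2,4-dimethoxy-6-pentylbenzoyl chloride
Product: 12 benzyl 4-[(2,4-dimethoxy-6-pentylbenzoyl)oxy]-2-hydroxy-6-pentylbenzoate
Conditions: Et3N, DMAP (cat.), CH2Cl2, 0 °C → rt (11, 1.05 equiv)
Reagents that add atoms: none
Why: DMAP-catalysed O-acylation of a phenol (nucleophilic acyl substitution): the B2 hydroxyl of 6 is hydrogen-bonded to the benzyl ester carbonyl and shielded by it, whereas the B4 hydroxyl is free, more acidic and unhindered, so one equivalent of 11 should acylate O4 only. The acylpyridinium ion formed from 11 compensates for the shielding of the carbonyl by its two ortho substituents.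

Step 7
Reactants: 12 benzyl 4-[(2,4-dimethoxy-6-pentylbenzoyl)oxy]-2-hydroxy-6-pentylbenzoate
Product: 13 4-[(2,4-dimethoxy-6-pentylbenzoyl)oxy]-2-hydroxy-6-pentylbenzoic acid
Conditions: H2 (1 atm), Pd/C (10%), EtOAc, rt
Reagents that add atoms: none
Why: Hydrogenolysis of a benzyl ester over Pd/C cleaves only the benzylic C–O bond; the aryl ester and methyl ethers stay intact, and no heat or acid is applied that could decarboxylate the 2-hydroxybenzoic acid. A non-alcoholic solvent avoids alcoholysis of the depside bond.

## Compound list

1 | benzyl acetoacetate (benzyl 3-oxobutanoate) | CC(=O)CC(=O)OCc1ccccc1 | starting material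
2 | methyl (E)-oct-2-enoate | CCCCC/C=C/C(=O)OC | starting material
3 | 1-benzyl 5-methyl 2-acetyl-3-pentylpentanedioate | CCCCCC(CC(=O)OC)C(C(C)=O)C(=O)OCc1ccccc1 | intermediate
4 | benzyl 2,4-dioxo-6-pentylcyclohexane-1-carboxylate | CCCCCC1CC(=O)CC(=O)C1C(=O)OCc1ccccc1 | intermediate
5 | benzyl 3-bromo-2,4-dioxo-6-pentylcyclohexane-1-carboxylate | CCCCCC1CC(=O)C(Br)C(=O)C1C(=O)OCc1ccccc1 | intermediate
6 | benzyl 2,4-dihydroxy-6-pentylbenzoate | CCCCCc1cc(O)cc(O)c1C(=O)OCc1ccccc1 | intermediate
7 | 1,3-dimethoxy-5-pentylbenzene | CCCCCc1cc(OC)cc(OC)c1 | starting material
8 | N-(2,4-dimethoxy-6-pentylbenzylidene)-N-methylmethanaminium chloride | CCCCCc1cc(OC)cc(OC)c1C=[N+](C)C.[Cl-] | intermediate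
9 | 2,4-dimethoxy-6-pentylbenzaldehyde | CCCCCc1cc(OC)cc(OC)c1C=O | intermediate
10 | 2,4-dimethoxy-6-pentylbenzoic acid | CCCCCc1cc(OC)cc(OC)c1C(=O)O | intermediate
11 | 2,4-dimethoxy-6-pentylbenzoyl chloride | CCCCCc1cc(OC)cc(OC)c1C(=O)Cl | intermediate
12 | benzyl 4-[(2,4-dimethoxy-6-pentylbenzoyl)oxy]-2-hydroxy-6-pentylbenzoate | CCCCCc1cc(OC(=O)c2c(CCCCC)cc(OC)cc2OC)cc(O)c1C(=O)OCc1ccccc1 | intermediate
13 | 4-[(2,4-dimethoxy-6-pentylbenzoyl)oxy]-2-hydroxy-6-pentylbenzoic acid | CCCCCc1cc(OC(=O)c2c(CCCCC)cc(OC)cc2OC)cc(O)c1C(=O)O | target

## Step count and risks

Total step count: 7. Longest linear sequence: 5 steps (7 → 9 → 10 → 11 → 12 → 13); the ring B branch (1 + 2 → 4 → 6, two steps) joins at step 6.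

Least certain steps:

Step 1 (key step). The most likely failures are ester exchange at the benzyl ester by the methoxide that the Claisen closure releases, and stalling at the open-chain adduct 3 with retro-Michael loss. Both can happen because the cyclization depends on a minor enolate in an equilibrium mixture while an alkoxide different from the ester group is present. The fallback sets out from 2 and comes back at 4. Ester 2 is converted with MeNHOMe·HCl and i-PrMgCl (THF, −20 °C) into (E)-N-methoxy-N-methyloct-2-enamide F1, and MeMgBr (THF, 0 °C) then gives (E)-non-3-en-2-one F2, which can also be bought. Dibenzyl propanedioate F3 is added as its sodium enolate (NaOBn from NaH and BnOH, THF, reflux) to the beta carbon of F2. The adduct, dibenzyl 2-(2-oxononan-4-yl)propanedioate F4, is not isolated: its methyl ketone enolate closes onto one benzyl ester (B2–B3 bond in place of B3–B4) and expels benzyl alkoxide, which matches the ester, so exchange has no consequence. Acidification gives 4.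

Step 2. The most likely failures are further bromination of the electron-rich product by bromine transfer from 5, and loss of the benzyl group to HBr at 80 °C followed by decarboxylation of the freed hydroxy acid. Both arise because two equivalents of HBr are generated in a hot solution. The fallback sets out from 7 and comes back at 6, so ring B is taken from an existing arene and no dehydrogenation is needed. BBr3 (CH2Cl2, −78 °C → rt) demethylates 7 to 5-pentylbenzene-1,3-diol F5, which is also commercial. MeOMgOCO2Me (methyl magnesium carbonate) in DMF at 120 °C, followed by cold aqueous HCl, carboxylates F5 ortho to a phenolic oxygen through a magnesium chelate to give 2,4-dihydroxy-6-pentylbenzoic acid F6; any isomer carboxylated between the two hydroxyls would have to be separated. BnBr with KHCO3 in DMF at rt then alkylates only the carboxylate to give 6.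

Step 6. The most likely failure is slow acyl transfer from a carbonyl shielded by two ortho substituents; if the reaction is then forced, hydrolysis of 11 or a second acylation at O2 competes. The fallback sets out from 10 (with 6) and comes back at 12, replacing base-mediated acyl transfer by an acid-mediated one. Acid 10 is treated with (CF3CO)2O in toluene (0 °C → rt) to form 2,4-dimethoxy-6-pentylbenzoic trifluoroacetic anhydride F7 in the flask. The electron-rich acyl group of F7 transfers readily, in acylium-like fashion, to the free B4 hydroxyl of 6 without any base. The chelated B2 hydroxyl should stay free, and any phenol trifluoroacetate is cleaved on aqueous work-up.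

Step 3. The most likely failure is attack at the position between the two methoxy groups, which would give the isomeric aldehyde, or incomplete conversion of a ring position flanked by two substituents. The fallback sets out from 7 and comes back at 10, and it also bypasses step 4. NBS in MeCN at 0 °C brominates 7 para to a methoxy group to give 2-bromo-1,5-dimethoxy-3-pentylbenzene F8. Bromine–lithium exchange with n-BuLi (THF, −78 °C) gives (2,4-dimethoxy-6-pentylphenyl)lithium F9, which is quenched with CO2 and acidified to give 10. The carbon substituent is thereby placed by the position of the halogen.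

## Further compounds

F1 | step 1 | (E)-N-methoxy-N-methyloct-2-enamide | CCCCC/C=C/C(=O)N(C)OC
F2 | step 1 | (E)-non-3-en-2-one | CCCCC/C=C/C(C)=O
F3 | step 1 | dibenzyl propanedioate (dibenzyl malonate) | O=C(CC(=O)OCc1ccccc1)OCc1ccccc1
F4 | step 1 | dibenzyl 2-(2-oxononan-4-yl)propanedioate | CCCCCC(CC(C)=O)C(C(=O)OCc1ccccc1)C(=O)OCc1ccccc1
F5 | step 2 | 5-pentylbenzene-1,3-diol | CCCCCc1cc(O)cc(O)c1
F6 | step 2 | 2,4-dihydroxy-6-pentylbenzoic acid | CCCCCc1cc(O)cc(O)c1C(=O)O
F7 | step 6 | 2,4-dimethoxy-6-pentylbenzoic trifluoroacetic anhydride | CCCCCc1cc(OC)cc(OC)c1C(=O)OC(=O)C(F)(F)F
F8 | step 3 | 2-bromo-1,5-dimethoxy-3-pentylbenzene | CCCCCc1cc(OC)cc(OC)c1Br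
F9 | step 3 | (2,4-dimethoxy-6-pentylphenyl)lithium | [Li]c1c(OC)cc(OC)cc1CCCCC
A1 | alternative 1 | benzyl 2-(benzyloxy)-4-[(2,4-dihydroxy-6-pentylbenzoyl)oxy]-6-pentylbenzoate | CCCCCc1cc(OC(=O)c2c(CCCCC)cc(O)cc2O)cc(OCc2ccccc2)c1C(=O)OCc1ccccc1
A2 | alternative 1 | 6-(2,4-dioxononyl)-2,2-dimethyl-4H-1,3-dioxin-4-one | CCCCCC(=O)CC(=O)CC1=CC(=O)OC(C)(C)O1
A3 | alternative 1 | benzyl 2-(benzyloxy)-4-hydroxy-6-pentylbenzoate | CCCCCc1cc(O)cc(OCc2ccccc2)c1C(=O)OCc1ccccc1
A4 | alternative 1 | benzyl 2-(benzyloxy)-6-pentyl-4-[(3,5,7-trioxododecanoyl)oxy]benzoate | CCCCCC(=O)CC(=O)CC(=O)CC(=O)Oc1cc(CCCCC)c(C(=O)OCc2ccccc2)c(OCc2ccccc2)c1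
A5 | alternative 2 | benzyl 2-hydroxy-6-pentyl-4-(triisopropylsilyloxy)benzoate | CCCCCc1cc(O[Si](C(C)C)(C(C)C)C(C)C)cc(O)c1C(=O)OCc1ccccc1
A6 | alternative 2 | benzyl (E)-5-diazo-4-oxo-3-pentylpent-2-enoate | CCCCC/C(=C\C(=O)OCc1ccccc1)C(=O)C=[N+]=[N-]
A7 | alternative 2 | (triisopropylsilyloxy)acetylene | C#CO[Si](C(C)C)(C(C)C)C(C)C
A8 | alternative 3 | benzyl 2-(benzyloxy)-4-[(4-hydroxy-2-methoxy-6-pentylbenzoyl)oxy]-6-pentylbenzoate | CCCCCc1cc(OC(=O)c2c(CCCCC)cc(O)cc2OC)cc(OCc2ccccc2)c1C(=O)OCc1ccccc1
A9 | alternative 3 | 1,1-dimethoxy-3-(trimethylsilyloxy)buta-1,3-diene | COC(OC)=CC(=C)O[Si](C)(C)C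
A10 | alternative 3 | benzyl 2-(benzyloxy)-4-(oct-2-ynoyloxy)-6-pentylbenzoate | CCCCCC#CC(=O)Oc1cc(CCCCC)c(C(=O)OCc2ccccc2)c(OCc2ccccc2)c1
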